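The share of the partner charge that has become target by a given hour stays nearly the same from one run to the next in the runs so far. Call it the partner share: target made, divided by c_partner at the start.

| setting | south-west | north-west | north-east | south | east |
|---|---|---|---|---|---|
| substrate | 0.600 M | 0.240 M | 0.600 M | 0.600 M | 0.600 M |
| partner | 0.480 M | 0.120 M | 0.240 M | 0.480 M | 0.480 M |
| free catalyst | 0.00120 M | 0.00120 M | 0.00120 M | 0.00120 M | 0.00120 M |
| target |  |  |  | 0.180 M |  |
| time |  |  |  |  | 1900 h |

- south-west run (time / h: [target] / M): 13: 0.045; 24: 0.081; 46: 0.137; 88: 0.209; 170: 0.295; 320: 0.327
- north-west run (time / h: [target] / M): 13: 0.011; 24: 0.020; 46: 0.033; 88: 0.054; 170: 0.075; 320: 0.084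
- north-east run (time / h: [target] / M): 13: 0.022; 24: 0.044; 46: 0.066; 88: 0.112; 170: 0.149; 320: 0.168
- south run (time / h: [target] / M): 13: 0.229; 24: 0.264; 46: 0.325; 88: 0.391; 170: 0.472; 320: 0.504

(standard deviation of a reading: 0.003 M)

* reaction order in [partner] at the outset, round the charge of the south-west run, defined at two percent of the substrate turned into target
* reaction order in [substrate] at the outset, round the charge of the south-west run, defined at two percent of the substrate turned into target (one fixed amount of target, the same in the runs compared)
* target in the east run at 1900 h, as a share of the substrate charged

- Overall: substrate + partner -> target, with free catalyst as catalyst.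
- Constant volume, constant temperature.
- An order is taken over about fifteen percent of the charge, up and down.

At 320 h the partner share reads 0.681 in the south-west run, 0.700 in the north-west run and 0.700 in the north-east run, though c_partner ranges from 0.120 M to 0.480 M and c_substrate from 0.240 M to 0.600 M. The south run, with target added, has made 0.324 M by then, against 0.327 M in the south-west run. Partner is the limiting reagent in the south-west charge, at 0.480 M against 0.600 M of substrate.

Both sides accept this pattern, but they dispute why the curve flattens. The forecast says “That points to catalyst dying with time”, and gives an order of 1 in partner, 0 in substrate and 58% for the east run, which has the south-west charge.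

My view is that the catalyst holds steady and partner leaks away by a second first-order drain beside the one to target, both pseudo-first-order. Then the share climbs to a ceiling, and the rest of the partner goes elsewhere.

My reckoning uses two readings. The south-west run at 24 h gives a target drain of 0.00770 h⁻¹. The mean share at 320 h over the south-west, north-west and north-east runs is 0.694. If that share is near its ceiling, both drains together run at about 0.0111 h⁻¹, so 0.0287 of the climb was still to come at 320 h.

Dividing it out gives 0.714: this is the ceiling share, the fraction of the partner charge that ends as target at the end of the climb. By 1900 h the clock has run 21.1 of my time constants, so on this reckoning the east run sits at its ceiling. That makes 57.1% of the substrate, my number, which differs from the forecast's 58%.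

    free catalyst + substrate → loaded catalyst + by-product (105.1 M⁻¹ h⁻¹)
    loaded catalyst + partner → target + free catalyst (9.180 M⁻¹ h⁻¹)
    partner → lost reagent (0.003485 h⁻¹)
    free catalyst + impurity → spent catalyst

The east run reaches 55.9% at 1900 h, with orders of 0.97 in partner and 0.067 in substrate, the latter above the forecast's 0. The scheme has partner leaking at 0.00348 h⁻¹, and its one step that spends catalyst goes at once, so the leak view stands. Catalyst does die at the very start, where impurity takes 2.78 × 10⁻⁴ M, a quarter of the free catalyst charged, at once. Put on the south run, the ceiling share and target drain give 193 h for making half the substrate's worth of target, and that run took 194 h.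

Readings and results are simulated for an exercise, and the scatter is random.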